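The readings stem from a simulated flask for substances that don't exist, and the scatter is random.

**Two slowdowns.** In the winter run the target's gain slowed more than the fall of its feed, the starting material, seems to allow.

| setting | winter | flask |
|---|---|---|
| starting material | 10 mM | 10 mM |
| gas phase | 0.32 mM (held) | 0.32 mM (held) |
| protic impurity | 0.10 mM | 0.200 mM |
| remark | run made earlier |  |
| time |  | 80 min |

- winter (time / min: target / %, starting material / %): 0.667: 3, 88; 2.00: 12, 73; 4.00: 18, 60; 6.00: 20, 45; 8.00: 26, 39

(readings scatter by 2 percentage points)

* target at 80 min, in percent of the starting material charged
* the change that raises the amount of target at 80 min, in percent of the starting material charged most ("none" if none brings more than 2 percentage points) (theta / gamma / none)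
* amount of target at 80 min, in percent of the starting material charged, after theta

- the numbers in the tables scatter with a standard deviation of 2 percentage points
- at the start none of the gas phase is in solution
- no earlier run changes the charge of protic impurity; that part of a forecast is a guess

- theta: doubling the transfer coefficient of the gas phase, all else as stated
- gamma: doubling the saturation concentration of gas phase, all else as stated

**The mismatch.** In the winter run, up to 2.00 min, the target, P, gained 0.0600 min⁻¹ of the charge, while the starting material, A, averaged 86.5 %. From 4.00 min to 8.00 min, P gained 0.0200 min⁻¹, a third of that, yet A averaged 48.0 %, about half.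

**Means.** I replaced each stretch by its means, with P made at a·A and lost at b·P. Ignoring loss, the first stretch gives a = 0.0694 min⁻¹. The later stretch, with P averaging 21.3 %, gives b = 0.0623 min⁻¹. With that b, the loss in the first stretch comes to 0.00374 min⁻¹, less than its gain of 0.0600 min⁻¹, so ignoring it cost little. So I read the mismatch as a loss of target, and ρ = a/b comes to 1.11: the tracking ratio of P to A at which making and loss balance (a steady state).

**My reckoning.** The inverse of A rose nearly straight, as in a second-order fall, at 0.196 min⁻¹, so I put A at 6.01 % by 80 min. A then shrinks by 0.0118 min⁻¹ of itself, slower than b, so I took P to follow A and expected 6.67 %. The extra protic impurity, 1.00 % of the charge, I guessed harmless, and the readings did not part theta from gamma.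

**The forecast.** It gave 40 % (28 % to 48 %), 44 % after theta, and gamma as best, holding that “the rest is lost to a competing path”.

**The result.** The flask gave 6.39 %, and 6.39 % after theta; gamma moved it by −5 percentage points, so the best change is none.

    gas phase ⇌ dissolved gas, rate k1*(csat - [dissolved gas]) (kL = 1.60 s⁻¹)
    starting material + dissolved gas ⇌ target (K = 6000 M⁻¹, k = 3.30 M⁻¹ s⁻¹)
    dissolved gas + target → over-reacted product (k = 1.70 M⁻¹ s⁻¹)
    starting material + protic impurity → quenched substrate (k = 6.10 M⁻¹ s⁻¹)
    2 starting material → homo dimer (k = 0.0830 M⁻¹ s⁻¹)

The flask held 4.45 % starting material at 80.0 min, below my 6.01 %, and ρ = 1.11 on that amount gives 4.94 %, less than the 6.39 % of target it held. The neighbouring flask, read at 20.0 min, held 19.4 % starting material; ρ makes that 21.5 % target, and it held 24.0 %.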